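Readings and results were computed with constants of no real substance, and the scatter is random.

Amounts first: each flask holds the two substrates equally, with a single-handed free catalyst, and the flasks differ in coupling partner.

| flask | left-handed substrate | right-handed substrate | coupling partner | free catalyst | remark | time |
|---|---|---|---|---|---|---|
| cedar | 0.050 M | 0.050 M | 0.34 equiv | 0.8 mol% | run made earlier |  |
| oak | 0.050 M | 0.050 M | 1.3 equiv | 0.8 mol% | run made earlier |  |
| red | 0.050 M | 0.050 M | 2.00 equiv | 0.8 mol% |  | 20 min |
| green | 0.050 M | 0.050 M | 0.500 equiv | 0.8 mol% |  | 20 min |

- cedar (time / min: left-handed product / %, right-handed product / %): 0.500: 0, 1.5; 1.50: 1.9, 1.9; 3.00: 2.0, 0.2; 4.00: 2.9, 1.0; 6.00: 2.9, 2.5; 8.00: 2.3, 1.4; 10.0: 2.9, 3.9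
- oak (time / min: left-handed product / %, right-handed product / %): 0.833: 0.7, 1.8; 1.33: 5.0, 2.4; 2.00: 2.1, 3.0; 3.00: 6.9, 2.2; 4.00: 7.1, 4.6; 6.00: 6.5, 6.7; 10.0: 11.3, 8.1

(standard deviation of a reading: 1 percentage point)

1. the flask that ends with the higher excess of left-handed product over right-handed product in the product, or "neither" when 2 percentage points or less lies between them (red / green / neither)
2. excess of left-handed product over right-handed product in the product at the end, red
3. excess of left-handed product over right-handed product in the product at the end, green

- free catalyst is single-handed; left-handed substrate and right-handed substrate are mirror images of each other, charged as a racemate, each of them at the stated concentration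
- the numbers in the tables scatter with a standard deviation of 1 percentage point
- an excess is the difference of the two amounts in percent of their sum
- an excess is below zero if the other one leads

Which concentration sets the order of the rate? I look at [coupling partner]. At 10.0 min, oak holds 19.4 % of product and cedar 6.80 %. So 3.82-fold the partner gave 2.85-fold the product, roughly first order.

And the excess? If both products form at about the same order in [coupling partner], it cancels in their ratio. So I pool cedar and oak.

What moves the pooled excess, then? Time. Around 3.50 min it reads 40.5 %. At 10.0 min it reads 8.40 %, which is less. That gives 2.86 min as the fade time, the time in which the excess falls to half .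

Isn't the late figure weak? Yes. It carries about 7.63 % of scatter, so its sign is barely safe.

What do you commit to? Carried on to 20 min, the excess is 0.746 % in both red and green. Both flasks then carry the same estimate, so the gap between them lies within the margin of 2 percentage points, and I say neither.

The forecast says red, with −14 % for red and −17 % for green, from “a left-selective channel that dies with time, plus a persistent right-selective channel”. Its sign differs from mine.

The flasks give neither: 0.948 % for red and 1.21 % for green.

    coupling partner + free catalyst + left-handed substrate → free catalyst + left-handed product (k = 2400 M⁻² min⁻¹)
    free catalyst → spent catalyst (k = 0.130 min⁻¹)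
    left-handed substrate ⇌ right-handed substrate (k = 0.0220 min⁻¹)
    coupling partner + free catalyst + right-handed substrate → free catalyst + right-handed product (k = 780 M⁻² min⁻¹)
    left-handed product ⇌ right-handed product (k = 0.230 min⁻¹)

With the passing of left-handed product into right-handed product taken away, both ways, green ends at 49.5 %, not 1.21 %, the largest single effect ; the products move towards thermodynamic control. Green with red's partner ends at 0.948 %, so the equivalents are not the reason. A fade time of 2.86 min gave 0.746 %, and a second flask, red with 3.2 mol% of free catalyst, ends at 0.327 %.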